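The two hindered arenes are never coupled directly. Instead, ring A'' of the 4'''-hydroxyflavone half is grown around C8'', an alkyne carbon already bonded to C8 of the acacetin half. The feature exploited is the phloroglucinol pattern of ring A'' (oxygens on C5'', C7'', C8a''), in which C8'' lies between C7''–O and C8a''–O. Heating 5,7-di-O-benzyl-8-(triisopropylsilyloxyethynyl)acacetin with 3-ethoxycyclobutenone forms C8''–C8a'', C6''–C7'' and C4a''–C8a'' in one operation. It delivers ring A'' with three differentiated oxygens: free phenol, silyl ether, ethyl ether. The single free phenol then steers formylation to C4a'', from which ring C'' is closed through an ynone.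

Key step: step 6

Assumption: the target string fixes no configuration for the C8–C8'' axis, so the biaryl is made as the racemate; unit 1 carries plain and single-primed locants, unit 2 double- and triple-primed locants.

Step 1
Reactants: 1 acacetin (5,7-dihydroxy-4'-methoxyflavone)
Product: 2 5,7-bis(benzyloxy)-4'-methoxyflavone
Conditions: BnBr (3 equiv), K2CO3 (4 equiv), DMF, 80 °C
Reagents that add atoms: benzyl bromide, BrCc1ccccc1
Why: Williamson ether synthesis, in which excess base and heat in DMF also alkylate the 5-OH that is hydrogen-bonded to the C4 carbonyl, so that no acidic or ketene-trapping hydroxyl reaches steps 5 and 6.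

Step 2
Reactants: 2 5,7-bis(benzyloxy)-4'-methoxyflavone
Product: 3 5,7-bis(benzyloxy)-8-iodo-4'-methoxyflavone
Conditions: I2, CF3CO2Ag, CH2Cl2, 0 °C → rt
Reagents that add atoms: iodine, II
Why: Electrophilic aromatic iodination by the acyl hypoiodite formed in the flask, which in 5,7-dialkoxyflavones goes to C8, the most nucleophilic ring carbon and a less crowded one than C6 between its two benzyloxy groups.

Step 3
Reactants: 3 5,7-bis(benzyloxy)-8-iodo-4'-methoxyflavone; 4 trimethylsilylacetylene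
Product: 5 5,7-bis(benzyloxy)-4'-methoxy-8-[(trimethylsilyl)ethynyl]flavone
Conditions: PdCl2(PPh3)2 (5 mol %), CuI (10 mol %), Et3N, DMF, 70 °C
Reagents that add atoms: none
Why: Sonogashira coupling, in which zerovalent palladium inserts into the C8–I bond and the slim copper acetylide is transferred without trouble from the two ortho oxygens.

Step 4
Reactants: 5 5,7-bis(benzyloxy)-4'-methoxy-8-[(trimethylsilyl)ethynyl]flavone
Product: 6 5,7-bis(benzyloxy)-8-ethynyl-4'-methoxyflavone
Conditions: K2CO3 (cat.), MeOH–CH2Cl2, rt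
Reagents that add atoms: none
Why: Methoxide-catalysed protodesilylation of the alkynyl C–Si bond, to which benzyl ethers and the chromone are inert.

Step 5
Reactants: 6 5,7-bis(benzyloxy)-8-ethynyl-4'-methoxyflavone
Product: 9 5,7-bis(benzyloxy)-4'-methoxy-8-[(triisopropylsilyloxy)ethynyl]flavone, via lithium acetylide 7 (not isolated), via lithium ynolate 8 (not isolated)
Conditions: LiHMDS, THF, −78 °C; t-BuOOLi (from anhydrous t-BuOOH + LiHMDS), −78 → 0 °C; TIPSOTf, −78 → 0 °C
Reagents that add atoms: tert-butyl hydroperoxide (used as its lithium salt, delivers O), CC(C)(C)OO; triisopropylsilyl triflate, CC(C)[Si](OS(=O)(=O)C(F)(F)F)(C(C)C)C(C)C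
Why: Oxidation of a lithium acetylide with lithium tert-butyl peroxide to the ynolate followed by O-silylation, where non-nucleophilic LiHMDS removes only the alkyne proton, 2-arylchromones resist nucleophilic hydroperoxide attack, and the bulky hard silyl triflate reacts at oxygen rather than carbon.

Step 6
Reactants: 9 5,7-bis(benzyloxy)-4'-methoxy-8-[(triisopropylsilyloxy)ethynyl]flavone; 10 3-ethoxycyclobut-2-en-1-one
Product: 15 8-[4-ethoxy-2-hydroxy-6-(triisopropylsilyloxy)phenyl]-5,7-bis(benzyloxy)-4'-methoxyflavone, via vinylketene 11 (not isolated), via cyclobutenone adduct 12 (not isolated), via dienylketene 13 (not isolated), via cyclohexadienone 14 (not isolated)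
Conditions: 10 (1.5 equiv, added in portions), toluene (0.3 M), sealed tube, 80 → 115 °C
Reagents that add atoms: none
Why: Danheiser benzannulation: 10 opens thermally by a four-electron electrocyclic reaction to (1-ethoxyvinyl)ketene 11 (ethoxy on the carbon next to the ketene CH), and the carbon of 9 that carries the flavonyl group, made nucleophilic by the ynol oxygen, attacks the ketene carbonyl carbon in a (2+2) cycloaddition that gives 12 and sets C8''–C8a'' and C6''–C7''. 12 opens again to dienylketene 13, and ring A'' closes by a thermal disrotatory six-electron electrocyclisation that joins C4a'' to C8a'' (the very contact cut in the first opening), after which dienone 14 enolises to phenol 15. The closest known reaction type is the annulation of cyclobutenone-derived vinylketenes with triisopropylsilyloxyalkynes to monosilylated resorcinols; here only the 3-alkoxy substituent and the aryl group on the alkyne are new. The selectivity needed is the orientation of the (2+2) step, and the polarisation of the O–C≡C unit secures it, so the flavonyl group ends between the free O8a''–H and the O7'' silyl ether while the ethoxy group lands on C5''. No stereocentre survives (C4 of 12 is lost on ring opening) and the C8–C8'' axis arises as a racemate. All hydroxyl groups of 9 are benzylated, so nothing but the alkyne can trap the ketenes, and the bulky silyl group slows oxygen-to-carbon silyl migration at the reaction temperature.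

Step 7
Reactants: 15 8-[4-ethoxy-2-hydroxy-6-(triisopropylsilyloxy)phenyl]-5,7-bis(benzyloxy)-4'-methoxyflavone
Product: 17 8-[4-ethoxy-3-formyl-2-hydroxy-6-(triisopropylsilyloxy)phenyl]-5,7-bis(benzyloxy)-4'-methoxyflavone, via hydroxymethyl phenol 16 (not isolated)
Conditions: MgCl2, Et3N, (CH2O)n, MeCN, reflux; then 1 M HCl
Reagents that add atoms: paraformaldehyde (reacts as formaldehyde), C=O
Why: Casnati–Skattebøl ortho-formylation, in which the magnesium phenoxide of O8a'' delivers bound formaldehyde only to the one free ortho carbon C4a'' (the other is C8'') and a second formaldehyde accepts hydride from 16, so the para carbon C6'' and ring A of unit 1 stay untouched.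

Step 8
Reactants: 17 8-[4-ethoxy-3-formyl-2-hydroxy-6-(triisopropylsilyloxy)phenyl]-5,7-bis(benzyloxy)-4'-methoxyflavone; 18 1-(benzyloxy)-4-ethynylbenzene
Product: 20 5,7-bis(benzyloxy)-8-{3-[3-(4-benzyloxyphenyl)-1-hydroxyprop-2-yn-1-yl]-4-ethoxy-2-hydroxy-6-(triisopropylsilyloxy)phenyl}-4'-methoxyflavone (diastereomer mixture), via alkynylmagnesium bromide 19 (not isolated)
Conditions: 18 (2.5 equiv), EtMgBr (2.4 equiv), THF, 40 °C; then 17, 0 °C → rt; crude product carried on
Reagents that add atoms: none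
Why: 1,2-Addition of an alkynyl Grignard reagent to an aldehyde, in which the first equivalent forms a magnesium phenoxide whose chelate with the formyl oxygen activates the aldehyde over the vinylogous-ester carbonyl of unit 1, and the carbinol centre forms without control because step 9 erases it.

Step 9
Reactants: 20 propargylic alcohol from step 8
Product: 21 5,7-bis(benzyloxy)-8-{3-[3-(4-benzyloxyphenyl)prop-2-ynoyl]-4-ethoxy-2-hydroxy-6-(triisopropylsilyloxy)phenyl}-4'-methoxyflavone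
Conditions: MnO2 (excess), CH2Cl2, rt
Reagents that add atoms: none
Why: MnO2 oxidation of an alcohol that is both benzylic and propargylic, mild enough for the phenol, the silyl ether and the benzyl ethers.

Step 10
Reactants: 21 ynone from step 9
Product: 23 5,7,4'''-tris(benzyloxy)-5''-ethoxy-7''-hydroxy-4'-methoxy-8,8''-biflavone, via silyl-protected biflavone 22 (not isolated)
Conditions: DMAP (20 mol %), DMF, 40 °C; then TBAF, AcOH, THF, 0 °C
Reagents that add atoms: none
Why: DMAP-catalysed 6-endo cycloisomerisation of an o-alkynoylphenol (conjugate addition of DMAP, then addition–elimination by O8a'' at C2'') closes ring C'' as the flavone rather than the 5-exo aurone, and buffered fluoride then cleaves the aryl silyl ether that the para carbonyl C4'' has activated.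

Step 11
Reactants: 23 5,7,4'''-tris(benzyloxy)-5''-ethoxy-7''-hydroxy-4'-methoxy-8,8''-biflavone
Product: 24 4'-O-methylcupressuflavone (5,7,5'',7'',4'''-pentahydroxy-4'-methoxy-8,8''-biflavone)
Conditions: BCl3 (excess), C6HMe5, CH2Cl2, −78 °C → rt; then H2O
Reagents that add atoms: none
Why: Lewis-acid ether cleavage, in which BCl3 with pentamethylbenzene as cation scavenger removes the three benzyl ethers in the cold and, on warming, the boron chelate between O4'' and O5'' activates only the peri ethyl ether for chloride attack, whereas BCl3 leaves the unchelated, carbonyl-conjugated 4'-methoxy group alone.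

Compound list
1 | acacetin | COc1ccc(cc1)-c1cc(=O)c2c(O)cc(O)cc2o1 | starting material
2 | 5,7-bis(benzyloxy)-4'-methoxyflavone | COc1ccc(cc1)-c1cc(=O)c2c(OCc3ccccc3)cc(OCc3ccccc3)cc2o1 | intermediate
3 | 5,7-bis(benzyloxy)-8-iodo-4'-methoxyflavone | COc1ccc(cc1)-c1cc(=O)c2c(OCc3ccccc3)cc(OCc3ccccc3)c(I)c2o1 | intermediate
4 | trimethylsilylacetylene | C[Si](C)(C)C#C | starting material
5 | 5,7-bis(benzyloxy)-4'-methoxy-8-[(trimethylsilyl)ethynyl]flavone | COc1ccc(cc1)-c1cc(=O)c2c(OCc3ccccc3)cc(OCc3ccccc3)c(C#C[Si](C)(C)C)c2o1 | intermediate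
6 | 5,7-bis(benzyloxy)-8-ethynyl-4'-methoxyflavone | COc1ccc(cc1)-c1cc(=O)c2c(OCc3ccccc3)cc(OCc3ccccc3)c(C#C)c2o1 | intermediate
7 | lithium acetylide of 6 | COc1ccc(cc1)-c1cc(=O)c2c(OCc3ccccc3)cc(OCc3ccccc3)c(C#C[Li])c2o1 | intermediate
8 | lithium 2-[5,7-bis(benzyloxy)-4'-methoxyflavon-8-yl]ethynolate | [Li+].COc1ccc(cc1)-c1cc(=O)c2c(OCc3ccccc3)cc(OCc3ccccc3)c(C#C[O-])c2o1 | intermediate
9 | 5,7-bis(benzyloxy)-4'-methoxy-8-[(triisopropylsilyloxy)ethynyl]flavone | COc1ccc(cc1)-c1cc(=O)c2c(OCc3ccccc3)cc(OCc3ccccc3)c(C#CO[Si](C(C)C)(C(C)C)C(C)C)c2o1 | intermediate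
10 | 3-ethoxycyclobut-2-en-1-one | CCOC1=CC(=O)C1 | starting material
11 | 3-ethoxybuta-1,3-dien-1-one, (1-ethoxyvinyl)ketene | CCOC(=C)C=C=O | intermediate
12 | 4-(1-ethoxyvinyl)-2-[5,7-bis(benzyloxy)-4'-methoxyflavon-8-yl]-3-(triisopropylsilyloxy)cyclobut-2-en-1-one (racemic) | COc1ccc(cc1)-c1cc(=O)c2c(OCc3ccccc3)cc(OCc3ccccc3)c(C3=C(O[Si](C(C)C)(C(C)C)C(C)C)C(C(=C)OCC)C3=O)c2o1 | intermediate
13 | (3E)-5-ethoxy-2-[5,7-bis(benzyloxy)-4'-methoxyflavon-8-yl]-3-(triisopropylsilyloxy)hexa-1,3,5-trien-1-one | COc1ccc(cc1)-c1cc(=O)c2c(OCc3ccccc3)cc(OCc3ccccc3)c(C(=C=O)/C(O[Si](C(C)C)(C(C)C)C(C)C)=C\C(=C)OCC)c2o1 | intermediate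
14 | 5-ethoxy-2-[5,7-bis(benzyloxy)-4'-methoxyflavon-8-yl]-3-(triisopropylsilyloxy)cyclohexa-2,4-dien-1-one | COc1ccc(cc1)-c1cc(=O)c2c(OCc3ccccc3)cc(OCc3ccccc3)c(C3=C(O[Si](C(C)C)(C(C)C)C(C)C)C=C(OCC)CC3=O)c2o1 | intermediate
15 | 8-[4-ethoxy-2-hydroxy-6-(triisopropylsilyloxy)phenyl]-5,7-bis(benzyloxy)-4'-methoxyflavone (racemic axis) | COc1ccc(cc1)-c1cc(=O)c2c(OCc3ccccc3)cc(OCc3ccccc3)c(-c3c(O)cc(OCC)cc3O[Si](C(C)C)(C(C)C)C(C)C)c2o1 | intermediate
16 | 8-[4-ethoxy-2-hydroxy-3-(hydroxymethyl)-6-(triisopropylsilyloxy)phenyl]-5,7-bis(benzyloxy)-4'-methoxyflavone | COc1ccc(cc1)-c1cc(=O)c2c(OCc3ccccc3)cc(OCc3ccccc3)c(-c3c(O)c(CO)c(OCC)cc3O[Si](C(C)C)(C(C)C)C(C)C)c2o1 | intermediate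
17 | 8-[4-ethoxy-3-formyl-2-hydroxy-6-(triisopropylsilyloxy)phenyl]-5,7-bis(benzyloxy)-4'-methoxyflavone | COc1ccc(cc1)-c1cc(=O)c2c(OCc3ccccc3)cc(OCc3ccccc3)c(-c3c(O)c(C=O)c(OCC)cc3O[Si](C(C)C)(C(C)C)C(C)C)c2o1 | intermediate
18 | 1-(benzyloxy)-4-ethynylbenzene | C#Cc1ccc(OCc2ccccc2)cc1 | starting material
19 | [(4-benzyloxyphenyl)ethynyl]magnesium bromide | Br[Mg]C#Cc1ccc(OCc2ccccc2)cc1 | intermediate
20 | 5,7-bis(benzyloxy)-8-{3-[3-(4-benzyloxyphenyl)-1-hydroxyprop-2-yn-1-yl]-4-ethoxy-2-hydroxy-6-(triisopropylsilyloxy)phenyl}-4'-methoxyflavone (carbinol centre uncontrolled) | COc1ccc(cc1)-c1cc(=O)c2c(OCc3ccccc3)cc(OCc3ccccc3)c(-c3c(O)c(C(O)C#Cc4ccc(OCc5ccccc5)cc4)c(OCC)cc3O[Si](C(C)C)(C(C)C)C(C)C)c2o1 | intermediate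
21 | 5,7-bis(benzyloxy)-8-{3-[3-(4-benzyloxyphenyl)prop-2-ynoyl]-4-ethoxy-2-hydroxy-6-(triisopropylsilyloxy)phenyl}-4'-methoxyflavone | COc1ccc(cc1)-c1cc(=O)c2c(OCc3ccccc3)cc(OCc3ccccc3)c(-c3c(O)c(C(=O)C#Cc4ccc(OCc5ccccc5)cc4)c(OCC)cc3O[Si](C(C)C)(C(C)C)C(C)C)c2o1 | intermediate
22 | 5,7,4'''-tris(benzyloxy)-5''-ethoxy-4'-methoxy-7''-(triisopropylsilyloxy)-8,8''-biflavone | COc1ccc(cc1)-c1cc(=O)c2c(OCc3ccccc3)cc(OCc3ccccc3)c(-c3c(O[Si](C(C)C)(C(C)C)C(C)C)cc(OCC)c4c(=O)cc(-c5ccc(OCc6ccccc6)cc5)oc34)c2o1 | intermediate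
23 | 5,7,4'''-tris(benzyloxy)-5''-ethoxy-7''-hydroxy-4'-methoxy-8,8''-biflavone | COc1ccc(cc1)-c1cc(=O)c2c(OCc3ccccc3)cc(OCc3ccccc3)c(-c3c(O)cc(OCC)c4c(=O)cc(-c5ccc(OCc6ccccc6)cc5)oc34)c2o1 | intermediate
24 | 4'-O-methylcupressuflavone (racemic axis) | COc1ccc(cc1)-c1cc(=O)c2c(O)cc(O)c(-c3c(O)cc(O)c4c(=O)cc(-c5ccc(O)cc5)oc34)c2o1 | target

Total step count: 11. Longest linear sequence: 11 steps (1 → 24); compounds 4, 10 and 18 are bought.

Steps most likely to fail

Step 6.
- Risk: the vinylogous-ester stabilisation of 10 may push its ring opening to temperatures at which silicon in 9 migrates from oxygen to carbon. The ketene may also oligomerise, or surplus ketene may acylate the newly formed phenol.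
- Fallback: it sets out from iodide 3 and returns at 15, making the biaryl bond directly.
- Acid-catalysed mono-etherification of phloroglucinol with ethanol gives 5-ethoxybenzene-1,3-diol F1. MOMCl and iPr2NEt turn this into 1-ethoxy-3,5-bis(methoxymethoxy)benzene F2.
- Directed ortho-lithiation (n-BuLi, THF, 0 °C) between the two acetal oxygens, then B(OiPr)3 and mild acid, gives [4-ethoxy-2,6-bis(methoxymethoxy)phenyl]boronic acid F3.
- Suzuki–Miyaura coupling with 3 (Pd(OAc)2, SPhos, K3PO4, toluene–water, 100 °C) gives 5,7-bis(benzyloxy)-8-[4-ethoxy-2,6-bis(methoxymethoxy)phenyl]-4'-methoxyflavone F4.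
- Dilute HCl in methanol frees 5,7-bis(benzyloxy)-8-(4-ethoxy-2,6-dihydroxyphenyl)-4'-methoxyflavone F5. One equivalent of TIPSOTf with 2,6-lutidine then silylates one of its two equivalent hydroxyl groups to give 15.

Step 5.
- Risk: oxygen transfer to the hindered aryl acetylide may be slower than attack of peroxide, amide or ynolate on the chromone. The ynolate may also silylate at carbon.
- Fallback: it sets out from iodide 3 and returns at 9 without organolithium or peroxide reagents.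
- Hydroxycarbonylation (Pd(OAc)2, dppf, CO, H2O, Et3N, DMF) gives 5,7-bis(benzyloxy)-4'-methoxyflavone-8-carboxylic acid F6. Oxalyl chloride with catalytic DMF gives 5,7-bis(benzyloxy)-4'-methoxyflavone-8-carbonyl chloride F7.
- Trimethylsilyldiazomethane gives 5,7-bis(benzyloxy)-8-(diazoacetyl)-4'-methoxyflavone F8. TIPSOTf with iPr2NEt silylates the diazo carbon to 5,7-bis(benzyloxy)-8-[diazo(triisopropylsilyl)acetyl]-4'-methoxyflavone F9.
- Catalytic CuOTf then expels nitrogen. A 1,3-shift of silicon from carbon to oxygen and a 1,2-shift of the aryl group follow, a known entry to 1-aryl-2-siloxyalkynes, and give 9.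

Step 8.
- Risk: the Grignard reagent may also add to the C4 carbonyl of unit 1. The very electron-rich o-hydroxybenzylic propargylic alcohol may ionise towards a quinone methide during work-up.
- Fallback: it sets out from 17 and returns at 23, masking the phenol so that a neutral aldehyde meets only a slight excess of nucleophile.
- TBSOTf and 2,6-lutidine give 8-[2-(tert-butyldimethylsilyloxy)-4-ethoxy-3-formyl-6-(triisopropylsilyloxy)phenyl]-5,7-bis(benzyloxy)-4'-methoxyflavone F10.
- Reagent 19 (1.2 equiv, THF, −20 °C) gives the corresponding O-silylated propargylic alcohol F11, and MnO2 gives the O-silylated ynone F12.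
- KF with 18-crown-6 in dry DMF releases the O8a'' phenoxide, which closes ring C'' 6-endo under aprotic conditions. The same reagent strips the second silyl group to give 23.

Further compounds
F1 | step 6 | 5-ethoxybenzene-1,3-diol | CCOc1cc(O)cc(O)c1
F2 | step 6 | 1-ethoxy-3,5-bis(methoxymethoxy)benzene | CCOc1cc(OCOC)cc(OCOC)c1
F3 | step 6 | [4-ethoxy-2,6-bis(methoxymethoxy)phenyl]boronic acid | CCOc1cc(OCOC)c(B(O)O)c(OCOC)c1
F4 | step 6 | 5,7-bis(benzyloxy)-8-[4-ethoxy-2,6-bis(methoxymethoxy)phenyl]-4'-methoxyflavone | COc1ccc(cc1)-c1cc(=O)c2c(OCc3ccccc3)cc(OCc3ccccc3)c(-c3c(OCOC)cc(OCC)cc3OCOC)c2o1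
F5 | step 6 | 5,7-bis(benzyloxy)-8-(4-ethoxy-2,6-dihydroxyphenyl)-4'-methoxyflavone | COc1ccc(cc1)-c1cc(=O)c2c(OCc3ccccc3)cc(OCc3ccccc3)c(-c3c(O)cc(OCC)cc3O)c2o1
F6 | step 5 | 5,7-bis(benzyloxy)-4'-methoxyflavone-8-carboxylic acid | COc1ccc(cc1)-c1cc(=O)c2c(OCc3ccccc3)cc(OCc3ccccc3)c(C(O)=O)c2o1
F7 | step 5 | 5,7-bis(benzyloxy)-4'-methoxyflavone-8-carbonyl chloride | COc1ccc(cc1)-c1cc(=O)c2c(OCc3ccccc3)cc(OCc3ccccc3)c(C(Cl)=O)c2o1
F8 | step 5 | 5,7-bis(benzyloxy)-8-(diazoacetyl)-4'-methoxyflavone | COc1ccc(cc1)-c1cc(=O)c2c(OCc3ccccc3)cc(OCc3ccccc3)c(C(=O)C=[N+]=[N-])c2o1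
F9 | step 5 | 5,7-bis(benzyloxy)-8-[diazo(triisopropylsilyl)acetyl]-4'-methoxyflavone | COc1ccc(cc1)-c1cc(=O)c2c(OCc3ccccc3)cc(OCc3ccccc3)c(C(=O)C(=[N+]=[N-])[Si](C(C)C)(C(C)C)C(C)C)c2o1
F10 | step 8 | 8-[2-(tert-butyldimethylsilyloxy)-4-ethoxy-3-formyl-6-(triisopropylsilyloxy)phenyl]-5,7-bis(benzyloxy)-4'-methoxyflavone | COc1ccc(cc1)-c1cc(=O)c2c(OCc3ccccc3)cc(OCc3ccccc3)c(-c3c(O[Si](C)(C)C(C)(C)C)c(C=O)c(OCC)cc3O[Si](C(C)C)(C(C)C)C(C)C)c2o1
F11 | step 8 | O-silylated propargylic alcohol (2-O-TBS ether of 20) | COc1ccc(cc1)-c1cc(=O)c2c(OCc3ccccc3)cc(OCc3ccccc3)c(-c3c(O[Si](C)(C)C(C)(C)C)c(C(O)C#Cc4ccc(OCc5ccccc5)cc4)c(OCC)cc3O[Si](C(C)C)(C(C)C)C(C)C)c2o1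
F12 | step 8 | O-silylated ynone (2-O-TBS ether of 21) | COc1ccc(cc1)-c1cc(=O)c2c(OCc3ccccc3)cc(OCc3ccccc3)c(-c3c(O[Si](C)(C)C(C)(C)C)c(C(=O)C#Cc4ccc(OCc5ccccc5)cc4)c(OCC)cc3O[Si](C(C)C)(C(C)C)C(C)C)c2o1
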